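**Retrosynthetic overview**

1. Target 41 ⇐ protected macrocycle 37 (desilylation, oxidation to the α-keto ester, saponification) ⇐ seco compound 36 by macrocyclic Suzuki coupling of the diene C(sp2)–C(sp2) bond.
2. 36 ⇐ diazo ketone 33 + spirotetronic acid 14. Key step: photochemical Wolff ring contraction of the six-membered thianone to a thiolanylidene ketene, which C-acylates the tetronic acid.
3. 33 ⇐ thian-4-one 15: dehydrogenation, asymmetric glycolate Mukaiyama–Michael addition, crotonaldehyde Michael addition, Julia–Kocienski olefination with sulfone 30 (from acrolein 24), diazo transfer.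
4. 14 ⇐ Diels–Alder reaction of triene 4 with the lactic-acid-derived methylene dioxolanone 9, dioxolanone → tetronic acid, cross-metathesis.
5. Ring order: cyclohexene → spirotetronate → thiolane (by contraction of the bought thiane ring) → 19-membered macrocycle.

Assumption: the silyloxy-bearing carbon of the glycolate unit introduced in step 9 is carried as a mixture of epimers (it becomes the ketone in step 21) and is written without a stereodescriptor; compounds marked as starting materials are taken as commercial.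

**Route**

Step 1
Reactants: 1 pent-1-en-4-yne; 2 (E)-2-bromobut-2-ene
Product: 4 (2E,4E)-3-methylocta-2,4,7-triene, via alkenylzirconocene 3 (not isolated)
Conditions: Cp2Zr(H)Cl, THF, rt; then 2, Pd(PPh3)4 (5 mol%), ZnCl2, THF, rt
Reagents that add atoms: none
Why: Hydrozirconation is selective for the terminal alkyne and syn, and the Negishi coupling with the (E)-bromide keeps both alkene geometries, giving the (2E,4E)-diene.

Step 2
Reactants: 5 (R)-lactic acid; 6 pivalaldehyde
Product: 7 (2R,5R)-2-tert-butyl-5-methyl-1,3-dioxolan-4-one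
Conditions: TsOH·H2O (cat.), H2SO4 (cat.), pentane, reflux (Dean–Stark); recrystallisation of the cis isomer
Reagents that add atoms: none
Why: Acid-catalysed acetalisation (Seebach dioxolanone) sets the acetal carbon (2R) cis to the lactate methyl under thermodynamic control.

Step 3
Reactants: 7 (2R,5R)-2-tert-butyl-5-methyl-1,3-dioxolan-4-one
Product: 9 (2R)-2-tert-butyl-5-methylidene-1,3-dioxolan-4-one, via bromide 8 (not isolated)
Conditions: NBS, AIBN (cat.), cyclohexane, reflux; then Et3N, CH2Cl2, 0 °C → rt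
Reagents that add atoms: none
Why: Wohl–Ziegler bromination at the lactate carbon followed by E2 loss of HBr gives the captodative dienophile, leaving the acetal stereocentre untouched.

Step 4
Reactants: 4 (2E,4E)-3-methylocta-2,4,7-triene; 9 (2R)-2-tert-butyl-5-methylidene-1,3-dioxolan-4-one
Product: 10 (2R,5S,6R,9R)-2-tert-butyl-8,9-dimethyl-6-(prop-2-en-1-yl)-1,3-dioxaspiro[4.5]dec-7-en-4-one
Conditions: toluene, BHT (cat.), 110 °C, sealed tube, 48 h
Reagents that add atoms: none
Why: Thermal Diels–Alder reaction in which the diene adds anti to the tert-butyl group with the lactone carbonyl exo, and the 3-methyl group steers the CH2 terminus of the dienophile to the methyl-bearing diene terminus, so the spiro carbon (5S) and both ring CH centres (6R,9R) are set together.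

Step 5
Reactants: 10 (2R,5S,6R,9R)-2-tert-butyl-8,9-dimethyl-6-(prop-2-en-1-yl)-1,3-dioxaspiro[4.5]dec-7-en-4-one; 11 methyl acetate
Product: 13 (5S,6R,9R)-4-hydroxy-8,9-dimethyl-6-(prop-2-en-1-yl)-1-oxaspiro[4.5]deca-3,7-dien-2-one, via hydroxy keto ester 12 (not isolated)
Conditions: LiN(iPr)2, 11 (3.5 equiv), THF, −78 °C; add 10, −78 → 0 °C; then 1 M HCl, rt
Reagents that add atoms: none
Why: Claisen-type acylation of the ester enolate by the dioxolanone carbonyl releases pivalaldehyde and the tertiary alkoxide, which lactonises onto the ester (dioxolanone route to tetronic acids) without touching a stereocentre.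

Step 6
Reactants: 13 (5S,6R,9R)-4-hydroxy-8,9-dimethyl-6-(prop-2-en-1-yl)-1-oxaspiro[4.5]deca-3,7-dien-2-one
Product: 14 (5S,6R,9R)-4-hydroxy-8,9-dimethyl-6-[(2E)-3-(4,4,5,5-tetramethyl-1,3,2-dioxaborolan-2-yl)prop-2-en-1-yl]-1-oxaspiro[4.5]deca-3,7-dien-2-one
Conditions: vinylboronic acid pinacol ester (3 equiv), second-generation Grubbs catalyst (5 mol%), CH2Cl2, 40 °C
Reagents that add atoms: vinylboronic acid pinacol ester, C=CB1OC(C)(C)C(C)(C)O1
Why: Olefin cross-metathesis of the terminal alkene gives the (E)-alkenylboronate under thermodynamic control, while the trisubstituted ring alkene and the tetronate enol are inert.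

Step 7
Reactants: 15 tetrahydro-4H-thiopyran-4-one
Product: 17 2,3-dihydro-4H-thiopyran-4-one, via 2-chlorothian-4-one 16 (not isolated)
Conditions: NCS, pyridine, CH2Cl2, 0 °C → rt
Reagents that add atoms: none
Why: α-Chlorination of the sulfide (Pummerer-type) and pyridine-mediated loss of HCl give the vinylogous thioester.

Step 8
Reactants: 18 methyl glycolate
Product: 20 1-methoxy-1,2-bis[(triethylsilyl)oxy]ethene, via silyl ether 19 (not isolated)
Conditions: Et3SiCl, Et3N, THF, 0 °C; then LiN(iPr)2, Et3SiCl, −78 °C → rt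
Reagents that add atoms: chlorotriethylsilane, CC[Si](Cl)(CC)CC
Why: O-Silylation of the alcohol and then enolisation with O-silylation of the ester give the silyl ketene acetal.

Step 9
Reactants: 17 2,3-dihydro-4H-thiopyran-4-one; 20 1-methoxy-1,2-bis[(triethylsilyl)oxy]ethene
Product: 21 methyl 2-[(2S)-4-[(triethylsilyl)oxy]-5,6-dihydro-2H-thiopyran-2-yl]-2-[(triethylsilyl)oxy]acetate
Conditions: Et3SiOTf (10 mol%), tert-leucine-derived arylpyrrolidine squaramide (10 mol%, antipode giving the 2S adduct), tBuOMe, −78 °C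
Reagents that add atoms: none
Why: Proposed new method: Et3SiOTf O-silylates the vinylogous thioester to a cyclic silyloxy thionium triflate, the squaramide binds the triflate so the cation sits in a chiral ion pair, the ketene acetal adds to the sulfur-bearing carbon on one face (setting 2S) and silyl transfer to triflate closes the cycle; the closest known reactions are hydrogen-bond-donor (anion-binding) catalysed additions of silyl ketene acetals to oxocarbenium and silyloxypyrylium ions and the racemic silyl-triflate-mediated Mukaiyama–Michael addition to thiochromones.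

Step 10
Reactants: 21 methyl 2-[(2S)-4-[(triethylsilyl)oxy]-5,6-dihydro-2H-thiopyran-2-yl]-2-[(triethylsilyl)oxy]acetate; 22 (E)-but-2-enal
Product: 23 methyl 2-[(2S,3S)-4-oxo-3-[(2S)-4-oxobutan-2-yl]thian-2-yl]-2-[(triethylsilyl)oxy]acetate
Conditions: (2R,5R)-5-benzyl-2-tert-butyl-3-methylimidazolidin-4-one·2,4-dinitrobenzoic acid (20 mol%), H2O (2 equiv), CH2Cl2, −40 °C
Reagents that add atoms: none
Why: Iminium-catalysed Mukaiyama–Michael addition in which the imidazolidinone fixes the enal face (methyl-bearing carbon S) and the regiodefined enol ether is attacked anti to its C2 substituent, giving the trans (2S,3S) ring, which is also the thermodynamic epimer at the ketone α-carbon.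

Step 11
Reactants: 24 acrolein
Product: 25 3-[(1-phenyl-1H-tetrazol-5-yl)sulfanyl]propanal
Conditions: 1-phenyl-1H-tetrazole-5-thiol, Et3N (5 mol%), CH2Cl2, 0 °C
Reagents that add atoms: 1-phenyl-1H-tetrazole-5-thiol, Sc1nnnn1-c1ccccc1
Why: Thia-Michael addition of the acidic heteroaryl thiol to the enal is fast and clean.

Step 12
Reactants: 25 3-[(1-phenyl-1H-tetrazol-5-yl)sulfanyl]propanal
Product: 26 (3S)-1-[(1-phenyl-1H-tetrazol-5-yl)sulfanyl]hex-5-yn-3-ol
Conditions: allenylboronic acid pinacol ester, (S)-TRIP [(S)-3,3'-bis(2,4,6-triisopropylphenyl)-1,1'-binaphthyl-2,2'-diyl hydrogen phosphate, 5 mol%], 4 Å MS, toluene, −20 °C; aq. NaHCO3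
Reagents that add atoms: allenylboronic acid pinacol ester, C=C=CB1OC(C)(C)C(C)(C)O1
Why: Chiral phosphoric acid-catalysed propargylation through a six-membered chair transition state, in which the (S)-catalyst directs si-face attack and sets the (S)-carbinol.

Step 13
Reactants: 26 (3S)-1-[(1-phenyl-1H-tetrazol-5-yl)sulfanyl]hex-5-yn-3-ol
Product: 27 5-{[(3S)-3-[(tert-butyldimethylsilyl)oxy]hex-5-yn-1-yl]sulfanyl}-1-phenyl-1H-tetrazole
Conditions: TBSCl, imidazole, DMF, rt
Reagents that add atoms: tert-butylchlorodimethylsilane, CC(C)(C)[Si](C)(C)Cl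
Why: Standard silylation of the secondary alcohol.

Step 14
Reactants: 27 5-{[(3S)-3-[(tert-butyldimethylsilyl)oxy]hex-5-yn-1-yl]sulfanyl}-1-phenyl-1H-tetrazole
Product: 29 5-{[(3S,5E)-3-[(tert-butyldimethylsilyl)oxy]-6-iodohex-5-en-1-yl]sulfanyl}-1-phenyl-1H-tetrazole, via alkenylzirconocene 28 (not isolated)
Conditions: Cp2Zr(H)Cl, THF, rt; then I2, 0 °C
Reagents that add atoms: iodine, II
Why: Syn hydrozirconation places zirconium at the terminal carbon and iodinolysis with retention gives only the (E)-vinyl iodide.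

Step 15
Reactants: 29 5-{[(3S,5E)-3-[(tert-butyldimethylsilyl)oxy]-6-iodohex-5-en-1-yl]sulfanyl}-1-phenyl-1H-tetrazole
Product: 30 5-{[(3S,5E)-3-[(tert-butyldimethylsilyl)oxy]-6-iodohex-5-en-1-yl]sulfonyl}-1-phenyl-1H-tetrazole
Conditions: (NH4)6Mo7O24·4H2O (10 mol%), 30% H2O2, EtOH, 0 °C → rt
Reagents that add atoms: hydrogen peroxide, OO
Why: Molybdate-catalysed peroxide oxidation takes the sulfide to the sulfone and leaves the vinyl iodide and silyl ether alone.

Step 16
Reactants: 30 5-{[(3S,5E)-3-[(tert-butyldimethylsilyl)oxy]-6-iodohex-5-en-1-yl]sulfonyl}-1-phenyl-1H-tetrazole; 23 methyl 2-[(2S,3S)-4-oxo-3-[(2S)-4-oxobutan-2-yl]thian-2-yl]-2-[(triethylsilyl)oxy]acetate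
Product: 31 methyl 2-[(2S,3S)-3-[(2S,4E,7R,9E)-7-[(tert-butyldimethylsilyl)oxy]-10-iododeca-4,9-dien-2-yl]-4-oxothian-2-yl]-2-[(triethylsilyl)oxy]acetate
Conditions: 30, KN(SiMe3)2, DME, −60 °C; then 23, −60 °C → rt
Reagents that add atoms: none
Why: Julia–Kocienski olefination in which the pre-metalated phenyltetrazolyl sulfone adds to the aldehyde much faster than to the hindered α-branched ketone and the potassium/DME conditions give the E-alkene.

Step 17
Reactants: 31 methyl 2-[(2S,3S)-3-[(2S,4E,7R,9E)-7-[(tert-butyldimethylsilyl)oxy]-10-iododeca-4,9-dien-2-yl]-4-oxothian-2-yl]-2-[(triethylsilyl)oxy]acetate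
Product: 33 methyl 2-[(2S,3S)-5-diazo-3-[(2S,4E,7R,9E)-7-[(tert-butyldimethylsilyl)oxy]-10-iododeca-4,9-dien-2-yl]-4-oxothian-2-yl]-2-[(triethylsilyl)oxy]acetate, via trifluoroacetyl ketone 32 (not isolated)
Conditions: LiN(SiMe3)2 (1.1 equiv), THF, −78 °C; CF3CO2CH2CF3; then MsN3, Et3N, H2O, MeCN, rt
Reagents that add atoms: methanesulfonyl azide, CS(=O)(=O)N=[N+]=[N-]
Why: Kinetic enolisation at the unsubstituted CH2 α-carbon, trifluoroacetylation and deacylative (Regitz-type) diazo transfer give the α-diazo ketone without enolising the tertiary α-centre or the less acidic silyloxy ester.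

Step 18
Reactants: 33 methyl 2-[(2S,3S)-5-diazo-3-[(2S,4E,7R,9E)-7-[(tert-butyldimethylsilyl)oxy]-10-iododeca-4,9-dien-2-yl]-4-oxothian-2-yl]-2-[(triethylsilyl)oxy]acetate; 14 (5S,6R,9R)-4-hydroxy-8,9-dimethyl-6-[(2E)-3-(4,4,5,5-tetramethyl-1,3,2-dioxaborolan-2-yl)prop-2-en-1-yl]-1-oxaspiro[4.5]deca-3,7-dien-2-one
Product: 36 (5S,6R,9R)-3-{(3R,4S,5S)-4-[(2S,4E,7R,9E)-7-[(tert-butyldimethylsilyl)oxy]-10-iododeca-4,9-dien-2-yl]-5-[2-methoxy-2-oxo-1-(triethylsilyloxy)ethyl]thiolane-3-carbonyl}-4-hydroxy-8,9-dimethyl-6-[(2E)-3-(4,4,5,5-tetramethyl-1,3,2-dioxaborolan-2-yl)prop-2-en-1-yl]-1-oxaspiro[4.5]deca-3,7-dien-2-one, via ketene 34 (not isolated), via enol ester 35 (not isolated)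
Conditions: hν (365 nm LED), 14 (1.2 equiv), Et3N (2 equiv), DMAP (0.3 equiv), CH2Cl2 (0.02 M), 0 °C, then rt, 12 h
Reagents that add atoms: none
Why: Proposed new method: 365 nm light expels N2 from the s-cis-locked cyclic diazo ketone with a concerted 1,2-shift of the ring carbon (Wolff rearrangement, retention at the migrating centre), contracting the thiane to a thiolan-3-ylidene ketene that the triethylammonium tetronate captures on oxygen, after which DMAP moves the acyl group from O to C3 and the base settles the new α-centre trans (3R); the closest known reactions are the photochemical Wolff ring contraction of 2-diazocycloalkanones with alcohol capture and the DCC/DMAP acylation–rearrangement of tetronic acids.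

Step 19
Reactants: 36 seco 3-acyl spirotetronic acid (name as in step 18)
Product: 37 protected macrocycle (skeleton and stereocentres of 41 but with OTBS at the carbinol and CH(OSiEt3)CO2Me in place of the oxoacetic acid)
Conditions: Pd(PPh3)4 (20 mol%), TlOEt, THF/H2O (3:1), 1 mM, rt
Reagents that add atoms: none
Why: Intramolecular Suzuki–Miyaura coupling at high dilution closes the 19-membered ring with retention of both alkene geometries, giving the (E,E)-diene.

Step 20
Reactants: 37 protected macrocycle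
Product: 38 macrocycle with free CH(OH)CO2Me (OTBS retained)
Conditions: HF·pyridine, pyridine, THF, 0 °C
Reagents that add atoms: none
Why: The triethylsilyl ether is cleaved far faster than the secondary tert-butyldimethylsilyl ether (selective desilylation).

Step 21
Reactants: 38 macrocyclic α-hydroxy ester
Product: 39 macrocyclic α-keto methyl ester (OTBS retained)
Conditions: Dess–Martin periodinane, NaHCO3, CH2Cl2, rt
Reagents that add atoms: none
Why: Dess–Martin oxidation tolerates the sulfide and diene, removes the epimeric carbinol, and the now acidic CH next to sulfur settles trans to its neighbour (S as in the target).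

Step 22
Reactants: 39 macrocyclic α-keto methyl ester
Product: 41 CNP0224658.3 (target), via hydroxy keto ester 40 (not isolated)
Conditions: HF·pyridine, THF, rt; then LiOH, THF/H2O, 0 °C; 1 M HCl to pH 3
Reagents that add atoms: lithium hydroxide, [Li+].[OH-]
Why: Fluoride desilylation followed by mild saponification of the activated α-keto methyl ester frees the alcohol and the acid without touching a fixed stereocentre.

**Compound list**

1 | pent-1-en-4-yne | C=CCC#C | starting material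
2 | (E)-2-bromobut-2-ene | C/C=C(/Br)C | starting material
3 | chlorobis(cyclopentadienyl)[(1E)-penta-1,4-dien-1-yl]zirconium | C=CC/C=C/[Zr](Cl)(C1C=CC=C1)C1C=CC=C1 | intermediate
4 | (2E,4E)-3-methylocta-2,4,7-triene | C/C=C(/C=C/CC=C)C | intermediate
5 | (R)-lactic acid | C[C@@H](O)C(=O)O | starting material
6 | pivalaldehyde | CC(C)(C)C=O | starting material
7 | (2R,5R)-2-tert-butyl-5-methyl-1,3-dioxolan-4-one | C[C@H]1O[C@@H](C(C)(C)C)OC1=O | intermediate
8 | (2S)-5-bromo-2-tert-butyl-5-methyl-1,3-dioxolan-4-one | CC1(Br)O[C@@H](C(C)(C)C)OC1=O | intermediate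
9 | (2R)-2-tert-butyl-5-methylidene-1,3-dioxolan-4-one | C=C1O[C@@H](C(C)(C)C)OC1=O | intermediate
10 | (2R,5S,6R,9R)-2-tert-butyl-8,9-dimethyl-6-(prop-2-en-1-yl)-1,3-dioxaspiro[4.5]dec-7-en-4-one | CC1=C[C@@H](CC=C)[C@]2(C[C@H]1C)O[C@@H](C(C)(C)C)OC2=O | intermediate
11 | methyl acetate | COC(C)=O | starting material
12 | methyl 3-[(1S,2R,5R)-1-hydroxy-4,5-dimethyl-2-(prop-2-en-1-yl)cyclohex-3-en-1-yl]-3-oxopropanoate | CC1=C[C@@H](CC=C)[C@@](O)(C[C@H]1C)C(=O)CC(=O)OC | intermediate
13 | (5S,6R,9R)-4-hydroxy-8,9-dimethyl-6-(prop-2-en-1-yl)-1-oxaspiro[4.5]deca-3,7-dien-2-one | CC1=C[C@@H](CC=C)[C@]2(C[C@H]1C)OC(=O)C=C2O | intermediate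
14 | (5S,6R,9R)-4-hydroxy-8,9-dimethyl-6-[(2E)-3-(4,4,5,5-tetramethyl-1,3,2-dioxaborolan-2-yl)prop-2-en-1-yl]-1-oxaspiro[4.5]deca-3,7-dien-2-one | CC1=C[C@@H](C/C=C/B3OC(C)(C)C(C)(C)O3)[C@]2(C[C@H]1C)OC(=O)C=C2O | intermediate
15 | tetrahydro-4H-thiopyran-4-one | O=C1CCSCC1 | starting material
16 | 2-chlorotetrahydro-4H-thiopyran-4-one | O=C1CCSC(Cl)C1 | intermediate
17 | 2,3-dihydro-4H-thiopyran-4-one | O=C1CCSC=C1 | intermediate
18 | methyl glycolate | COC(=O)CO | starting material
19 | methyl 2-[(triethylsilyl)oxy]acetate | COC(=O)CO[Si](CC)(CC)CC | intermediate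
20 | 1-methoxy-1,2-bis[(triethylsilyl)oxy]ethene | COC(O[Si](CC)(CC)CC)=CO[Si](CC)(CC)CC | intermediate
21 | methyl 2-[(2S)-4-[(triethylsilyl)oxy]-5,6-dihydro-2H-thiopyran-2-yl]-2-[(triethylsilyl)oxy]acetate | COC(=O)C(O[Si](CC)(CC)CC)[C@H]1SCCC(O[Si](CC)(CC)CC)=C1 | intermediate
22 | (E)-but-2-enal | C/C=C/C=O | starting material
23 | methyl 2-[(2S,3S)-4-oxo-3-[(2S)-4-oxobutan-2-yl]thian-2-yl]-2-[(triethylsilyl)oxy]acetate | O=CC[C@H](C)[C@@H]1[C@@H](C(O[Si](CC)(CC)CC)C(=O)OC)SCCC1=O | intermediate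
24 | acrolein | C=CC=O | starting material
25 | 3-[(1-phenyl-1H-tetrazol-5-yl)sulfanyl]propanal | O=CCCSc1nnnn1-c1ccccc1 | intermediate
26 | (3S)-1-[(1-phenyl-1H-tetrazol-5-yl)sulfanyl]hex-5-yn-3-ol | C#CC[C@H](O)CCSc1nnnn1-c1ccccc1 | intermediate
27 | 5-{[(3S)-3-[(tert-butyldimethylsilyl)oxy]hex-5-yn-1-yl]sulfanyl}-1-phenyl-1H-tetrazole | C#CC[C@H](O[Si](C)(C)C(C)(C)C)CCSc1nnnn1-c1ccccc1 | intermediate
28 | chlorobis(cyclopentadienyl){(1E,4S)-4-[(tert-butyldimethylsilyl)oxy]-6-[(1-phenyl-1H-tetrazol-5-yl)sulfanyl]hex-1-en-1-yl}zirconium | Cl[Zr](/C=C/C[C@H](O[Si](C)(C)C(C)(C)C)CCSc1nnnn1-c1ccccc1)(C1C=CC=C1)C1C=CC=C1 | intermediate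
29 | 5-{[(3S,5E)-3-[(tert-butyldimethylsilyl)oxy]-6-iodohex-5-en-1-yl]sulfanyl}-1-phenyl-1H-tetrazole | I/C=C/C[C@H](O[Si](C)(C)C(C)(C)C)CCSc1nnnn1-c1ccccc1 | intermediate
30 | 5-{[(3S,5E)-3-[(tert-butyldimethylsilyl)oxy]-6-iodohex-5-en-1-yl]sulfonyl}-1-phenyl-1H-tetrazole | I/C=C/C[C@H](O[Si](C)(C)C(C)(C)C)CCS(=O)(=O)c1nnnn1-c1ccccc1 | intermediate
31 | methyl 2-[(2S,3S)-3-[(2S,4E,7R,9E)-7-[(tert-butyldimethylsilyl)oxy]-10-iododeca-4,9-dien-2-yl]-4-oxothian-2-yl]-2-[(triethylsilyl)oxy]acetate | I/C=C/C[C@H](O[Si](C)(C)C(C)(C)C)C/C=C/C[C@H](C)[C@@H]1[C@@H](C(O[Si](CC)(CC)CC)C(=O)OC)SCCC1=O | intermediate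
32 | 5-(trifluoroacetyl) derivative of 31 (trifluoroacetyl on the CH2 carbon α to the ketone) | I/C=C/C[C@H](O[Si](C)(C)C(C)(C)C)C/C=C/C[C@H](C)[C@@H]1[C@@H](C(O[Si](CC)(CC)CC)C(=O)OC)SCC(C(=O)C(F)(F)F)C1=O | intermediate
33 | methyl 2-[(2S,3S)-5-diazo-3-[(2S,4E,7R,9E)-7-[(tert-butyldimethylsilyl)oxy]-10-iododeca-4,9-dien-2-yl]-4-oxothian-2-yl]-2-[(triethylsilyl)oxy]acetate | I/C=C/C[C@H](O[Si](C)(C)C(C)(C)C)C/C=C/C[C@H](C)[C@@H]1[C@@H](C(O[Si](CC)(CC)CC)C(=O)OC)SCC(=[N+]=[N-])C1=O | intermediate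
34 | methyl 2-[(2S,3S)-3-[(2S,4E,7R,9E)-7-[(tert-butyldimethylsilyl)oxy]-10-iododeca-4,9-dien-2-yl]-4-(oxomethylidene)thiolan-2-yl]-2-[(triethylsilyl)oxy]acetate (ketene) | I/C=C/C[C@H](O[Si](C)(C)C(C)(C)C)C/C=C/C[C@H](C)[C@@H]1[C@@H](C(O[Si](CC)(CC)CC)C(=O)OC)SCC1=C=O | intermediate
35 | 4-O-acyl tetronate (enol ester of 14 with the thiolane-3-carboxylic acid; epimers at the thiolane carbon bearing the acyl group) | I/C=C/C[C@H](O[Si](C)(C)C(C)(C)C)C/C=C/C[C@H](C)[C@@H]1[C@@H](C(O[Si](CC)(CC)CC)C(=O)OC)SCC1C(=O)OC1=CC(=O)O[C@]12C[C@@H](C)C(C)=C[C@H]2C/C=C/B3OC(C)(C)C(C)(C)O3 | intermediate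
36 | seco 3-acyl spirotetronic acid (full name in step 18) | I/C=C/C[C@H](O[Si](C)(C)C(C)(C)C)C/C=C/C[C@H](C)[C@@H]1[C@@H](C(O[Si](CC)(CC)CC)C(=O)OC)SC[C@H]1C(=O)C1=C(O)[C@@]2(C[C@@H](C)C(C)=C[C@H]2C/C=C/B3OC(C)(C)C(C)(C)O3)OC1=O | intermediate
37 | protected macrocycle: 41 with OTBS at the carbinol and CH(OSiEt3)CO2Me in place of C(=O)CO2H | CC1=C[C@H]2C/C=C/C=C/C[C@H](O[Si](C)(C)C(C)(C)C)C/C=C/C[C@H](C)[C@@H]3[C@@H](C(O[Si](CC)(CC)CC)C(=O)OC)SC[C@H]3C(=O)C3=C(O)[C@@]2(C[C@H]1C)OC3=O | intermediate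
38 | as 37 with free CH(OH)CO2Me | CC1=C[C@H]2C/C=C/C=C/C[C@H](O[Si](C)(C)C(C)(C)C)C/C=C/C[C@H](C)[C@@H]3[C@@H](C(O)C(=O)OC)SC[C@H]3C(=O)C3=C(O)[C@@]2(C[C@H]1C)OC3=O | intermediate
39 | TBS ether and methyl ester of 41 (α-keto methyl ester) | CC1=C[C@H]2C/C=C/C=C/C[C@H](O[Si](C)(C)C(C)(C)C)C/C=C/C[C@H](C)[C@@H]3[C@@H](C(=O)C(=O)OC)SC[C@H]3C(=O)C3=C(O)[C@@]2(C[C@H]1C)OC3=O | intermediate
40 | methyl ester of 41 (free secondary alcohol) | CC1=C[C@H]2C/C=C/C=C/C[C@H](O)C/C=C/C[C@H](C)[C@@H]3[C@@H](C(=O)C(=O)OC)SC[C@H]3C(=O)C3=C(O)[C@@]2(C[C@H]1C)OC3=O | intermediate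
41 | CNP0224658.3: 19-membered 3-acyl spirotetronic acid macrocycle with an all-trans 2,3,4-trisubstituted thiolane bearing the 2-oxoacetic acid | CC1=C[C@H]2C/C=C/C=C/C[C@H](O)C/C=C/C[C@H](C)[C@@H]3[C@@H](C(=O)C(=O)O)SC[C@H]3C(=O)C3=C(O)[C@@]2(C[C@H]1C)OC3=O | target

**Step count and risks**

Total step count: 22. Longest linear sequence: 12 steps (steps 11–15, then 16–22).

The three steps most likely to fail:

Step 9 (proposed new asymmetric addition; risk: low enantioselectivity or poor turnover). Fallback, setting out from 17 and 20 and coming back at 23: run the addition with Et3SiOTf alone, a known silyl-triflate-mediated Mukaiyama–Michael addition, to give the racemic enol ether F1. Submit F1 to the conditions of step 10; the imidazolidinone fixes the methyl-bearing centre in both ring enantiomers, so the products are diastereomers, 23 and its (2R,3R)-ring isomer F2. They are separated by chromatography, at most half of the material is kept, and the route resumes at 23.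

Step 10 (risk: the hindered, substituted enol ether reacts slowly or with poor diastereoselectivity, or the keto aldehyde undergoes aldol closure). Fallback, setting out from 21 and coming back at 23: TiCl4-mediated Mukaiyama–Michael addition of 21 to (4R)-4-benzyl-3-[(E)-but-2-enoyl]-1,3-oxazolidin-2-one in CH2Cl2 at −78 °C, where the chelated auxiliary controls the methyl-bearing centre, gives the imide F3. LiSEt in THF at 0 °C converts it to the thioester F4, and Fukuyama reduction (Et3SiH, palladium on carbon, acetone) gives the aldehyde 23.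

Step 18 (proposed new Wolff contraction with tetronate capture; risk: the ketene is lost to adventitious water or stops at the enol ester). Fallback, setting out from 33 and coming back at 36: irradiate 33 at 365 nm in THF/H2O, the known Wolff ring contraction with water capture, to give the thiolane carboxylic acid F5 after base equilibration to the trans isomer. Couple F5 with 14 using DCC, DMAP and Et3N in CH2Cl2, the known O-acylation and O-to-C acyl migration of tetronic acids, to give 36.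

**Further compounds**

F1 | step 9 | racemic methyl 2-[4-[(triethylsilyl)oxy]-5,6-dihydro-2H-thiopyran-2-yl]-2-[(triethylsilyl)oxy]acetate | COC(=O)C(O[Si](CC)(CC)CC)C1SCCC(O[Si](CC)(CC)CC)=C1
F2 | step 9 | methyl 2-[(2R,3R)-4-oxo-3-[(2S)-4-oxobutan-2-yl]thian-2-yl]-2-[(triethylsilyl)oxy]acetate | O=CC[C@H](C)[C@H]1[C@H](C(O[Si](CC)(CC)CC)C(=O)OC)SCCC1=O
F3 | step 10 | methyl 2-[(2S,3S)-3-[(2S)-4-[(4R)-4-benzyl-2-oxo-1,3-oxazolidin-3-yl]-4-oxobutan-2-yl]-4-oxothian-2-yl]-2-[(triethylsilyl)oxy]acetate | O=C1OC[C@@H](Cc2ccccc2)N1C(=O)C[C@H](C)[C@@H]1[C@@H](C(O[Si](CC)(CC)CC)C(=O)OC)SCCC1=O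
F4 | step 10 | S-ethyl (3S)-3-[(2S,3S)-2-[2-methoxy-2-oxo-1-(triethylsilyloxy)ethyl]-4-oxothian-3-yl]butanethioate | CCSC(=O)C[C@H](C)[C@@H]1[C@@H](C(O[Si](CC)(CC)CC)C(=O)OC)SCCC1=O
F5 | step 18 | (3R,4S,5S)-4-[(2S,4E,7R,9E)-7-[(tert-butyldimethylsilyl)oxy]-10-iododeca-4,9-dien-2-yl]-5-[2-methoxy-2-oxo-1-(triethylsilyloxy)ethyl]thiolane-3-carboxylic acid | I/C=C/C[C@H](O[Si](C)(C)C(C)(C)C)C/C=C/C[C@H](C)[C@@H]1[C@@H](C(O[Si](CC)(CC)CC)C(=O)OC)SC[C@H]1C(=O)O
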